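The oxolane (O1, C2–C5) with ketone carbon C6 on C3 and carbinol carbon C7 on C4 is read as two chalcone units, C6–C3–C2 and C5–C4–C7, joined α to α at C3–C4 and oxygenated at both 4-hydroxybenzylic carbons C2 and C7. The disconnection is therefore C3–C4, O1–C2 and O–C7. One oxidation of a 2',4'-di-O-benzyl-4-hydroxychalcone, whose phenol is flanked by two removable bromine atoms, pairs two phenoxyl radicals at C3–C4; both ketone oxygens and water then trap the quinone methides, giving a twofold-symmetric bis-hemiketal of two fused oxolanes that fixes C2, C3, C4 and C7. One hydride delivery at C5 and deprotection complete the target.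

Key step: step 3

Remark on the chemistry: atom numbers are those of the target oxolane (O1; C2 bears the 4-hydroxyphenyl ring, C3 the aroyl carbon C6, C4 the carbinol carbon C7, C5 the resorcinol ring); compounds 6 to 10 are racemic and are drawn as the enantiomer of the target series; the bromine atoms ortho to the free phenol are spectator blocking groups on an otherwise unchanged 2',4'-di-O-protected 4-hydroxychalcone, chosen because an unblocked 4-hydroxyphenyl radical pairs mainly through its ortho carbon or its oxygen, because they hold the C2 and C7 benzylic C–O bonds against acid in step 4, and because they leave together with the benzyl groups in step 6.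

Step 1
Reactants: 1 2,4-dihydroxyacetophenone; 2 benzyl bromide
Product: 3 1-[2,4-bis(benzyloxy)phenyl]ethan-1-one
Conditions: BnBr (2.4 equiv), K2CO3, DMF, 70 °C
Reagents that add atoms: benzyl bromide (2), BrCc1ccccc1
Why: Williamson ether synthesis; carbonate in warm DMF should alkylate the free 4-hydroxyl and the hydrogen-bonded 2-hydroxyl alike, and the 2-O-benzyl group later keeps this oxygen from closing a flavanone ring.

Step 2
Reactants: 3 1-[2,4-bis(benzyloxy)phenyl]ethan-1-one; 4 3,5-dibromo-4-hydroxybenzaldehyde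
Product: 5 (E)-1-[2,4-bis(benzyloxy)phenyl]-3-(3,5-dibromo-4-hydroxyphenyl)prop-2-en-1-one
Conditions: HCl (g), EtOH, 0 °C to rt
Reagents that add atoms: none
Why: Acid-catalysed Claisen–Schmidt (crossed aldol) condensation, in which the enol of 3 adds to the protonated aldehyde and dehydration gives the conjugated E-enone under thermodynamic control; acid avoids the phenoxide that would deactivate the aldehyde under base, so the phenol needs no protecting group.

Step 3
Reactants: 5 (E)-1-[2,4-bis(benzyloxy)phenyl]-3-(3,5-dibromo-4-hydroxyphenyl)prop-2-en-1-one (two molecules)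
Product: 8 rac-(2R,3R)-1,4-bis[2,4-bis(benzyloxy)phenyl]-2,3-bis[(R)-(3,5-dibromo-4-hydroxyphenyl)(hydroxy)methyl]butane-1,4-dione, via bis(quinone methide) 6 (not isolated), via bis-hemiketal 7 (not isolated)
Conditions: FeCl3·6H2O (2.5 equiv), acetone, argon, 0 °C to rt; then pH 7 phosphate buffer
Reagents that add atoms: water, O
Why: Proposed new method: trivalent iron should oxidise the acidic phenol of 5 to a phenoxyl radical with spin on oxygen, on the two ortho carbons and on the enone α-carbon, and because both ortho carbons carry bromine two radicals can pair productively only α to α (C3–C4), giving bis(quinone methide) 6; the nearest documented chemistry is the dehydrodimerisation of sinapic-type 4-hydroxycinnamic acids and cinnamyl alcohols by FeCl3 or peroxidase, which gives cis-fused bis-lactones and furofurans through the same pairing and double capture, and which is carried over here to a chalcone with a ketone oxygen as internal nucleophile. Both rings form in the 5-exo-trig mode: the carbonyl oxygen of each electron-rich 2,4-bis(benzyloxy)aryl ketone attacks the acid-activated methide carbon of the opposite half (O1–C2 and O–C7), and water from the hydrated salt adds to the resulting aryl-stabilised oxocarbenium centres C5 and C6, giving bis-hemiketal 7, the ring tautomer of 8. C3 and C4 are set in the radical pairing, and only the like (racemic) pairing can close two cis-fused five-membered rings, so the meso dimer is diverted to other products; C2 and C7 are set in the ring closures, where each bromophenol ring should take the exo position trans to the neighbouring ring-fusion bond, as in the furofuran lignans. The selectivities needed are α–α over α–ortho and α–O pairing, secured by the two bromine atoms, and capture by the ketone oxygen in preference to flavanone closure, secured by the benzyl ether on the 2-oxygen of the resorcinol ring, while a water-poor medium keeps the capture intramolecular and disfavours a water bridge between C2 and C7. The material is expected as the ring–chain mixture of 7 and 8, in which C5 and C6 are not yet fixed, and is carried on as such.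

Step 4
Reactants: 8 rac-(2R,3R)-1,4-bis[2,4-bis(benzyloxy)phenyl]-2,3-bis[(R)-(3,5-dibromo-4-hydroxyphenyl)(hydroxy)methyl]butane-1,4-dione (as its equilibrium mixture with 7)
Product: 10 rac-[2,4-bis(benzyloxy)phenyl]{(2R,3R,4R,5R)-5-[2,4-bis(benzyloxy)phenyl]-2-(3,5-dibromo-4-hydroxyphenyl)-4-[(R)-(3,5-dibromo-4-hydroxyphenyl)(hydroxy)methyl]oxolan-3-yl}methanone, via oxocarbenium ion 9 (not isolated)
Conditions: Et3SiH (1.1 equiv), BF3·OEt2 (1.5 equiv), CH2Cl2–MeCN, −78 °C; Et3N then NaHCO3 (aq) at −78 °C
Reagents that add atoms: none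
Why: Ionic hydrogenation (Lewis-acid reductive etherification of a γ-hydroxy ketone through its cyclic hemiketal): BF3 should ionise the C5 hemiketal to oxocarbenium ion 9, stabilised by the 2,4-bis(benzyloxy)phenyl ring while the electron-poor dibromophenol rings keep the C2 and C7 benzylic C–O bonds intact, and Et3SiH should deliver hydride to the face opposite the C4 and C3 substituents (the convex face if the second hemiketal ring is closed), which sets C5 with its aryl group cis to the C4 side chain; an endo aryl group at C5 strains the second hemiketal, so the other half should stay an open γ-hydroxy ketone and the reduction should stop after one site, the two sites being equivalent by symmetry.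

Step 5
Reactants: 10 rac-[2,4-bis(benzyloxy)phenyl]{(2R,3R,4R,5R)-5-[2,4-bis(benzyloxy)phenyl]-2-(3,5-dibromo-4-hydroxyphenyl)-4-[(R)-(3,5-dibromo-4-hydroxyphenyl)(hydroxy)methyl]oxolan-3-yl}methanone
Product: 11 [2,4-bis(benzyloxy)phenyl]{(2R,3R,4R,5R)-5-[2,4-bis(benzyloxy)phenyl]-2-(3,5-dibromo-4-hydroxyphenyl)-4-[(R)-(3,5-dibromo-4-hydroxyphenyl)(hydroxy)methyl]oxolan-3-yl}methanone (single enantiomer)
Conditions: preparative SFC, amylose tris(3,5-dimethylphenylcarbamate) chiral stationary phase, CO2–MeOH, 35 °C
Reagents that add atoms: none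
Why: Resolution of enantiomers by chromatography on a chiral stationary phase, in which no bond is made or broken; the four bromine atoms should allow the absolute configuration of each fraction to be assigned by anomalous X-ray scattering before the (2R,3R,4R,5R) antipode is carried on.

Step 6
Reactants: 11 [2,4-bis(benzyloxy)phenyl]{(2R,3R,4R,5R)-5-[2,4-bis(benzyloxy)phenyl]-2-(3,5-dibromo-4-hydroxyphenyl)-4-[(R)-(3,5-dibromo-4-hydroxyphenyl)(hydroxy)methyl]oxolan-3-yl}methanone
Product: 12 (2,4-dihydroxyphenyl){(2R,3R,4R,5R)-5-(2,4-dihydroxyphenyl)-4-[(R)-hydroxy(4-hydroxyphenyl)methyl]-2-(4-hydroxyphenyl)oxolan-3-yl}methanone (CNP0244141.1)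
Conditions: H2 (1 atm), Pd/C, NaOAc, EtOAc–MeOH, rt
Reagents that add atoms: none
Why: Heterogeneous catalytic hydrogenolysis, in which Pd/C should cleave the four benzyl aryl ethers and the four aryl C–Br bonds in one operation while NaOAc neutralises the hydrogen bromide, so that the benzylic C–O bonds at C2, C5 and C7, the hydrogen-bonded aryl ketone and all five stereocentres should stay untouched in the buffered neutral medium.

Compound list
1 | 2,4-dihydroxyacetophenone | CC(=O)c1ccc(O)cc1O | starting material
2 | benzyl bromide | BrCc1ccccc1 | starting material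
3 | 1-[2,4-bis(benzyloxy)phenyl]ethan-1-one | CC(=O)c1ccc(OCc2ccccc2)cc1OCc1ccccc1 | intermediate
4 | 3,5-dibromo-4-hydroxybenzaldehyde | O=Cc1cc(Br)c(O)c(Br)c1 | starting material
5 | (E)-1-[2,4-bis(benzyloxy)phenyl]-3-(3,5-dibromo-4-hydroxyphenyl)prop-2-en-1-one | O=C(/C=C/c1cc(Br)c(O)c(Br)c1)c1ccc(OCc2ccccc2)cc1OCc1ccccc1 | intermediate
6 | rac-(2S,3S)-1,4-bis[2,4-bis(benzyloxy)phenyl]-2,3-bis[(3,5-dibromo-4-oxocyclohexa-2,5-dien-1-ylidene)methyl]butane-1,4-dione, the like bis(quinone methide) | O=C(c1ccc(OCc2ccccc2)cc1OCc1ccccc1)[C@@H](C=C1C=C(Br)C(=O)C(Br)=C1)[C@H](C=C1C=C(Br)C(=O)C(Br)=C1)C(=O)c1ccc(OCc2ccccc2)cc1OCc1ccccc1 | intermediate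
7 | racemic cis-fused 4,8-bis[2,4-bis(benzyloxy)phenyl]-2,6-bis(3,5-dibromo-4-hydroxyphenyl)-3,7-dioxabicyclo[3.3.0]octane-4,8-diol, bromophenol rings exo, hemiketal hydroxyl groups drawn endo (mobile centres), ring tautomer of 8 | Oc1c(Br)cc(cc1Br)[C@@H]1O[C@](O)(c2ccc(OCc3ccccc3)cc2OCc2ccccc2)[C@@H]2[C@H]1[C@@](O)(c1ccc(OCc3ccccc3)cc1OCc1ccccc1)O[C@H]2c1cc(Br)c(O)c(Br)c1 | intermediate
8 | rac-(2R,3R)-1,4-bis[2,4-bis(benzyloxy)phenyl]-2,3-bis[(R)-(3,5-dibromo-4-hydroxyphenyl)(hydroxy)methyl]butane-1,4-dione, twofold-symmetric diketo-diol | O=C(c1ccc(OCc2ccccc2)cc1OCc1ccccc1)[C@@H]([C@@H](O)c1cc(Br)c(O)c(Br)c1)[C@H]([C@@H](O)c1cc(Br)c(O)c(Br)c1)C(=O)c1ccc(OCc2ccccc2)cc1OCc1ccccc1 | intermediate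
9 | racemic cyclic oxocarbenium ion at C5 (5-aryl-3,4-dihydro-2H-furan-1-ium carrying the C3 aroyl group, the C4 hydroxybenzyl group and the C2 bromophenol ring) | O=C(c1ccc(OCc2ccccc2)cc1OCc1ccccc1)[C@@H]1[C@H]([C@@H](O)c2cc(Br)c(O)c(Br)c2)C(c2ccc(OCc3ccccc3)cc2OCc2ccccc2)=[O+][C@H]1c1cc(Br)c(O)c(Br)c1 | intermediate
10 | rac-[2,4-bis(benzyloxy)phenyl]{(2R,3R,4R,5R)-5-[2,4-bis(benzyloxy)phenyl]-2-(3,5-dibromo-4-hydroxyphenyl)-4-[(R)-(3,5-dibromo-4-hydroxyphenyl)(hydroxy)methyl]oxolan-3-yl}methanone (2,3-trans, 3,4-cis, 4,5-cis) | O=C(c1ccc(OCc2ccccc2)cc1OCc1ccccc1)[C@@H]1[C@H]([C@@H](O)c2cc(Br)c(O)c(Br)c2)[C@H](c2ccc(OCc3ccccc3)cc2OCc2ccccc2)O[C@H]1c1cc(Br)c(O)c(Br)c1 | intermediate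
11 | the (2R,3R,4R,5R),(R) enantiomer of 10, single enantiomer | O=C(c1ccc(OCc2ccccc2)cc1OCc1ccccc1)[C@@H]1[C@H]([C@@H](O)c2cc(Br)c(O)c(Br)c2)[C@H](c2ccc(OCc3ccccc3)cc2OCc2ccccc2)O[C@H]1c1cc(Br)c(O)c(Br)c1 | intermediate
12 | (2,4-dihydroxyphenyl){(2R,3R,4R,5R)-5-(2,4-dihydroxyphenyl)-4-[(R)-hydroxy(4-hydroxyphenyl)methyl]-2-(4-hydroxyphenyl)oxolan-3-yl}methanone | O=C(c1ccc(O)cc1O)[C@@H]1[C@H]([C@@H](O)c2ccc(O)cc2)[C@H](c2ccc(O)cc2O)O[C@H]1c1ccc(O)cc1 | target

Total step count: 6. Longest linear sequence: 6 steps (1 → 3 → 5 → 8 → 10 → 11 → 12).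

Steps most likely to fail

Step 3. The radicals may pair through oxygen or with loss of bromine, the meso dimer may form, the quinone methides may tautomerise to the bis(arylidene) diketone before they are captured, water may bridge C2 and C7 to a 2,5-diaryloxolane, or the 1,4-diketone may dehydrate to a furan under the acidic iron salt. The fallback uses known chemistry, sets out from 4 and returns at 8. Knoevenagel–Doebner condensation of 4 with malonic acid (pyridine, piperidine, 90 °C) gives (E)-3-(3,5-dibromo-4-hydroxyphenyl)prop-2-enoic acid F1. Its dehydrodimerisation with FeCl3 in aqueous acetone, the documented reaction of 3,5-disubstituted 4-hydroxycinnamic acids in which each carboxyl group traps the opposite quinone methide, gives the racemic cis-fused exo,exo-diaryl bis-lactone F2, which already holds the relative configuration of C2, C3, C4 and C7. TBSCl and imidazole in DMF give the bis(silyl ether) of the bis-lactone F3. 1-Bromo-2,4-bis(benzyloxy)benzene F4, made from commercial 4-bromobenzene-1,3-diol, benzyl bromide 2 and K2CO3, is converted with n-BuLi in THF at −78 °C into [2,4-bis(benzyloxy)phenyl]lithium F5. Two equivalents of it add once to each lactone carbonyl of F3 at −78 °C, where the lithium hemiketalates do not collapse before work-up, to give the bis(silyl ether) of the diketo-diol F6. TBAF buffered with AcOH in THF at 0 °C then gives 8.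

Step 4. The reduction may run on to the second hemiketal, the C7 or C2 benzylic C–O bond may ionise, the new C5–O1 bond may reopen under the Lewis acid with loss of the kinetic C5 configuration, or the 1,4-dicarbonyl unit may cyclodehydrate. The fallback sets out from 8 and returns at 10; it removes the symmetry before the reduction. TBSCl (3 equiv) and imidazole in DMF silylate both phenols and, statistically, one of the two benzylic carbinols to give the tris(silyl ether) of the diketo-diol F7; under- and over-silylated material is returned to 8 with TBAF and AcOH. In F7 only the free carbinol can close a hemiketal, so Et3SiH and BF3·OEt2 at −78 °C meet a single site and should give the tris(silyl ether) of the oxolane F8 with no possibility of a second reduction. TBAF buffered with AcOH in THF at 0 °C removes the three silyl groups and gives 10.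

Step 6. Benzylic C–O bonds, above all C5–O1 once the resorcinol ring is unmasked, may be hydrogenolysed while hydrogen bromide is being released, or the debromination may stall. The fallback sets out from 11 and returns at 12; it separates the two reductive events. H2, Pd/C and NH4OAc in MeOH–EtOAc, where the ammonium salt suppresses hydrogenolysis of benzylic C–O bonds (benzyl ethers included) and neutralises hydrogen bromide while aryl bromides are still cleaved, give the bromine-free tetrabenzyl ether F9. Its four benzyl ethers are then removed in a bromide-free neutral medium by catalytic transfer hydrogenolysis (Pd/C, cyclohexa-1,4-diene, EtOH, rt), stopped as soon as the phenols are free, to give 12.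

Further compounds
F1 | step 3 | (E)-3-(3,5-dibromo-4-hydroxyphenyl)prop-2-enoic acid | OC(=O)/C=C/c1cc(Br)c(O)c(Br)c1
F2 | step 3 | racemic cis-fused 2,6-bis(3,5-dibromo-4-hydroxyphenyl)-3,7-dioxabicyclo[3.3.0]octane-4,8-dione, aryl groups exo | Oc1c(Br)cc(cc1Br)[C@@H]1OC(=O)[C@@H]2[C@H]1C(=O)O[C@H]2c1cc(Br)c(O)c(Br)c1
F3 | step 3 | bis(tert-butyldimethylsilyl) ether of F2 at both phenols | CC(C)(C)[Si](C)(C)Oc1c(Br)cc(cc1Br)[C@@H]1OC(=O)[C@@H]2[C@H]1C(=O)O[C@H]2c1cc(Br)c(O[Si](C)(C)C(C)(C)C)c(Br)c1
F4 | step 3 | 1-bromo-2,4-bis(benzyloxy)benzene | Brc1ccc(OCc2ccccc2)cc1OCc1ccccc1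
F5 | step 3 | [2,4-bis(benzyloxy)phenyl]lithium | [Li]c1ccc(OCc2ccccc2)cc1OCc1ccccc1
F6 | step 3 | bis(tert-butyldimethylsilyl) ether of 8 at both phenols | O=C(c1ccc(OCc2ccccc2)cc1OCc1ccccc1)[C@@H]([C@@H](O)c1cc(Br)c(O[Si](C)(C)C(C)(C)C)c(Br)c1)[C@H]([C@@H](O)c1cc(Br)c(O[Si](C)(C)C(C)(C)C)c(Br)c1)C(=O)c1ccc(OCc2ccccc2)cc1OCc1ccccc1
F7 | step 4 | tris(tert-butyldimethylsilyl) ether of 8 at both phenols and one benzylic carbinol | O=C(c1ccc(OCc2ccccc2)cc1OCc1ccccc1)[C@@H]([C@@H](O)c1cc(Br)c(O[Si](C)(C)C(C)(C)C)c(Br)c1)[C@H]([C@@H](O[Si](C)(C)C(C)(C)C)c1cc(Br)c(O[Si](C)(C)C(C)(C)C)c(Br)c1)C(=O)c1ccc(OCc2ccccc2)cc1OCc1ccccc1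
F8 | step 4 | tris(tert-butyldimethylsilyl) ether of 10 at both phenols and the C7 carbinol | O=C(c1ccc(OCc2ccccc2)cc1OCc1ccccc1)[C@@H]1[C@H]([C@@H](O[Si](C)(C)C(C)(C)C)c2cc(Br)c(O[Si](C)(C)C(C)(C)C)c(Br)c2)[C@H](c2ccc(OCc3ccccc3)cc2OCc2ccccc2)O[C@H]1c1cc(Br)c(O[Si](C)(C)C(C)(C)C)c(Br)c1
F9 | step 6 | [2,4-bis(benzyloxy)phenyl]{(2R,3R,4R,5R)-5-[2,4-bis(benzyloxy)phenyl]-4-[(R)-hydroxy(4-hydroxyphenyl)methyl]-2-(4-hydroxyphenyl)oxolan-3-yl}methanone | O=C(c1ccc(OCc2ccccc2)cc1OCc1ccccc1)[C@@H]1[C@H]([C@@H](O)c2ccc(O)cc2)[C@H](c2ccc(OCc3ccccc3)cc2OCc2ccccc2)O[C@H]1c1ccc(O)cc1
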